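**Retrosynthetic overview**
1. Numbering of the dihydrobenzofuran core: O1, C2, C3, C3a, C4–C7, C7a. Ring A is the 4-hydroxyphenyl on C2, ring B the benzo ring C3a–C7a, ring C the dihydrofuran, ring D the 3,5-dihydroxyphenyl on C3, and rings E/F the 6-hydroxybenzofuran on C6.
2. The last cut removes five acid-labile groups (three O-Boc, two O-MOM). The main cut takes O1–C2, C2–C3 and C3–ring D apart together and gives three pieces: a 2,6-bis(O-Boc)-4-(benzofuranyl)benzaldehyde (rings B, E, F and C3), a ring D Grignard reagent, and a chiral ring A benzyl sulfonium ylide (C2).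
3. In the forward direction, Grignard addition triggers Boc transfer and loss of tert-butyl carbonate to give an ortho-quinone methide. The ylide adds to C3, then phenoxide O1 displaces the sulfide from C2 and closes ring C ([4+1] annulation), which sets C2 and C3.
4. Enabling feature: in ring B, C3a lies between two equivalent oxygen-bearing carbons (C7a–O1 and C4–OH), so either O-Boc group unveils the same quinone methide C7a(=O)/C3a=C3 and no choice of oxygen arises. C2 is benzylic to the para-oxygenated ring A, so it can arrive as a semistabilised benzylide and carry the sulfonium leaving group.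
5. Ring order: rings E/F come ready-made with the boronic acid and are joined to ring B by Suzuki–Miyaura coupling. Ring C is the only ring built and is formed last.

Key step: step 8

Assumption: the benzylide of the (1R,4R,5R)-sulfide is taken to react with the facial sense that gives (R,R)-trans-diaryl epoxides with aldehydes. If the sense proves opposite, the (1S,4S,5S)-sulfide from (S)-limonene is used with no other change.

**Step 1**
Reactants: 1 4-bromo-2,6-dimethoxybenzaldehyde; 2 (6-methoxy-1-benzofuran-2-yl)boronic acid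
Product: 3 2,6-dimethoxy-4-(6-methoxy-1-benzofuran-2-yl)benzaldehyde
Conditions: Pd(OAc)2 (cat.), SPhos (cat.), K3PO4, THF/H2O, 40 °C
Reagents that add atoms: none
Why: Suzuki–Miyaura coupling in which the para-formyl group activates the C–Br bond and a fast catalyst at mild temperature should outrun protodeboronation of the 2-benzofuranylboronic acid; no stereocentre is formed.

**Step 2**
Reactants: 3 2,6-dimethoxy-4-(6-methoxy-1-benzofuran-2-yl)benzaldehyde
Product: 4 2,6-dihydroxy-4-(6-hydroxy-1-benzofuran-2-yl)benzaldehyde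
Conditions: BBr3 (5 equiv), CH2Cl2, −78 → 25 °C; then ice/H2O
Reagents that add atoms: none
Why: Lewis-acid aryl methyl ether cleavage, in which the two ethers ortho to the formyl group fall first by chelation and the benzofuran ether follows at room temperature, as is usual for 2-arylbenzofuran trimethyl ethers.

**Step 3**
Reactants: 4 2,6-dihydroxy-4-(6-hydroxy-1-benzofuran-2-yl)benzaldehyde
Product: 5 2,6-bis(tert-butoxycarbonyloxy)-4-[6-(tert-butoxycarbonyloxy)-1-benzofuran-2-yl]benzaldehyde
Conditions: Boc2O (3.6 equiv), DMAP (cat.), iPr2NEt, THF, 0 → 25 °C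
Reagents that add atoms: di-tert-butyl dicarbonate CC(C)(C)OC(=O)OC(=O)OC(C)(C)C
Why: DMAP-catalysed O-acylation turns all three phenols into aryl tert-butyl carbonates, which serve as protection and, for the two flanking groups, as the later trigger for the quinone methide.

**Step 4**
Reactants: 6 5-bromobenzene-1,3-diol
Product: 7 1-bromo-3,5-bis(methoxymethoxy)benzene
Conditions: MOMCl (2.5 equiv), iPr2NEt, CH2Cl2, 0 → 25 °C
Reagents that add atoms: chloromethyl methyl ether COCCl
Why: Williamson-type O-alkylation gives acetal ethers that tolerate organomagnesium formation and fall under the same acid treatment as the carbonates.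

**Step 5**
Reactants: 8 4-methylphenol
Product: 9 tert-butyl 4-methylphenyl carbonate
Conditions: Boc2O (1.1 equiv), DMAP (cat.), CH2Cl2, 25 °C
Reagents that add atoms: di-tert-butyl dicarbonate CC(C)(C)OC(=O)OC(=O)OC(C)(C)C
Why: DMAP-catalysed O-acylation of a single phenol, with no competing functional group.

**Step 6**
Reactants: 9 tert-butyl 4-methylphenyl carbonate
Product: 10 4-(bromomethyl)phenyl tert-butyl carbonate
Conditions: NBS (1.0 equiv), AIBN (cat.), PhCF3, 85 °C
Reagents that add atoms: N-bromosuccinimide O=C1CCC(=O)N1Br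
Why: Wohl–Ziegler benzylic bromination; the carbonate deactivates the ring toward ionic bromination and is thermally stable at this temperature.

**Step 7**
Reactants: 10 4-(bromomethyl)phenyl tert-butyl carbonate; 11 (1R,4R,5R)-4,7,7-trimethyl-6-thiabicyclo[3.2.1]octane (isothiocineole, commercial, also made in one step from (R)-limonene)
Product: 12 (1R,4R,5R,6R)-6-[4-(tert-butoxycarbonyloxy)benzyl]-4,7,7-trimethyl-6-thiabicyclo[3.2.1]octan-6-ium trifluoromethanesulfonate
Conditions: LiOSO2CF3 (5 equiv), CH2Cl2/H2O, 25 °C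
Reagents that add atoms: lithium trifluoromethanesulfonate [Li+].[O-]S(=O)(=O)C(F)(F)F
Why: SN2 S-alkylation with anion metathesis, in which the sulfide attacks through its exposed exo lone pair so that a single configuration at sulfur (6R) should result, and the non-nucleophilic triflate prevents reversal.

**Step 8**
Reactants: 5 2,6-bis(tert-butoxycarbonyloxy)-4-[6-(tert-butoxycarbonyloxy)-1-benzofuran-2-yl]benzaldehyde; 7 1-bromo-3,5-bis(methoxymethoxy)benzene; 12 (1R,4R,5R,6R)-6-[4-(tert-butoxycarbonyloxy)benzyl]-4,7,7-trimethyl-6-thiabicyclo[3.2.1]octan-6-ium trifluoromethanesulfonate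
Product: 19 tert-butyl 4-[(2S,3S)-3-[3,5-bis(methoxymethoxy)phenyl]-4-(tert-butoxycarbonyloxy)-6-[6-(tert-butoxycarbonyloxy)-1-benzofuran-2-yl]-2,3-dihydro-1-benzofuran-2-yl]phenyl carbonate, via aryl Grignard reagent 13 (not isolated), via bromomagnesium alkoxide 14 (not isolated), via Boc-shifted bromomagnesium phenoxide 15 (not isolated), via ortho-quinone methide 16 (not isolated), via sulfonium benzylide 17 (not isolated), via sulfonium phenoxide betaine 18 (not isolated)
Conditions: (a) 7, Mg, LiCl, THF, 25 °C; (b) 5, THF, −78 °C, add (a) (1.0 equiv); (c) separately 12 (1.3 equiv), LiN(SiMe3)2 (1.25 equiv), THF/CH2Cl2, −78 °C, cannulate into (b); −78 → −10 °C; aq NH4Cl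
Reagents that add atoms: none
Why: Proposed new method: Grignard reagent 13 adds to the formyl group of 5, alkoxide 14 takes over one flanking Boc group through a six-membered transition state (15), the phenoxide expels tert-butyl carbonate to unveil ortho-quinone methide 16 (C7a=O, C3a=C3), benzylide 17 attacks C3 in an aromatising and therefore irreversible 1,4-addition to give betaine 18, and phenoxide O1 then displaces the sulfide from C2. The closest known reaction types are the anionic Boc-transfer generation of ortho-quinone methides from O-Boc salicylaldehydes and organomagnesium reagents with capture by a third component, the trans-selective [4+1] annulation of ortho-quinone methides with sulfur ylides, and the addition/ring-closure reactions (epoxidation, aziridination, cyclopropanation) of chiral benzyl sulfonium ylides, whereas their merger and the use of a semistabilised chiral benzylide on an ortho-quinone methide are new. The only ring formed, ring C, closes 5-exo-tet with inversion at C2. C2 is controlled by the sulfide, because the benzylidene aryl group lies syn to the sulfur lone pair, the CMe2 flank shields one lobe of the ylide carbon, C3 bonds past the CH flank, and inversion then gives 2S, the same spatial sense as in the (R,R)-epoxides expected from this sulfide. C3 is set relative to C2 in the addition step by an open transition state that keeps rings A and D anti and so leads to the trans (2S,3S) isomer, while any syn betaine should end as the separable cis isomer and not as the enantiomer, because the electron-poor carbonate on ring A keeps the displacement invertive rather than ionising. The step needs addition to the aldehyde rather than to the carbonates (secured by the far more electrophilic formyl group at −78 °C), no choice between the two flanking oxygens (they are equivalent and give the same 16), and O- rather than C-closure (secured by the aromatic phenoxide).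

**Step 9**
Reactants: 19 tert-butyl 4-[(2S,3S)-3-[3,5-bis(methoxymethoxy)phenyl]-4-(tert-butoxycarbonyloxy)-6-[6-(tert-butoxycarbonyloxy)-1-benzofuran-2-yl]-2,3-dihydro-1-benzofuran-2-yl]phenyl carbonate
Product: 20 (2S,3S)-3-(3,5-dihydroxyphenyl)-6-(6-hydroxy-1-benzofuran-2-yl)-2-(4-hydroxyphenyl)-2,3-dihydro-1-benzofuran-4-ol
Conditions: HCl (3 M aq)/MeOH/THF, high dilution, 45 °C
Reagents that add atoms: none
Why: Acid-catalysed acetal and tert-butyl carbonate cleavage (global deprotection) removes all five groups without touching C3, and any reversible ionisation of the C2–O1 bond to the protonated para-quinone methide should reclose to the more stable trans isomer, so (2S,3S) is kept.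

**Compound list**
1 | 4-bromo-2,6-dimethoxybenzaldehyde | COc1cc(Br)cc(OC)c1C=O | starting material
2 | (6-methoxy-1-benzofuran-2-yl)boronic acid | COc1ccc2cc(B(O)O)oc2c1 | starting material
3 | 2,6-dimethoxy-4-(6-methoxy-1-benzofuran-2-yl)benzaldehyde | COc1ccc2cc(-c3cc(OC)c(C=O)c(OC)c3)oc2c1 | intermediate
4 | 2,6-dihydroxy-4-(6-hydroxy-1-benzofuran-2-yl)benzaldehyde | Oc1ccc2cc(-c3cc(O)c(C=O)c(O)c3)oc2c1 | intermediate
5 | 2,6-bis(tert-butoxycarbonyloxy)-4-[6-(tert-butoxycarbonyloxy)-1-benzofuran-2-yl]benzaldehyde | CC(C)(C)OC(=O)Oc1ccc2cc(-c3cc(OC(=O)OC(C)(C)C)c(C=O)c(OC(=O)OC(C)(C)C)c3)oc2c1 | intermediate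
6 | 5-bromobenzene-1,3-diol | Oc1cc(O)cc(Br)c1 | starting material
7 | 1-bromo-3,5-bis(methoxymethoxy)benzene | COCOc1cc(Br)cc(OCOC)c1 | intermediate
8 | 4-methylphenol | Cc1ccc(O)cc1 | starting material
9 | tert-butyl 4-methylphenyl carbonate | Cc1ccc(OC(=O)OC(C)(C)C)cc1 | intermediate
10 | 4-(bromomethyl)phenyl tert-butyl carbonate | BrCc1ccc(OC(=O)OC(C)(C)C)cc1 | intermediate
11 | (1R,4R,5R)-4,7,7-trimethyl-6-thiabicyclo[3.2.1]octane (isothiocineole) | C[C@@H]1CC[C@@H]2C[C@H]1SC2(C)C | starting material
12 | (1R,4R,5R,6R)-6-[4-(tert-butoxycarbonyloxy)benzyl]-4,7,7-trimethyl-6-thiabicyclo[3.2.1]octan-6-ium trifluoromethanesulfonate | C[C@@H]1CC[C@@H]2C[C@H]1[S@@+](Cc1ccc(OC(=O)OC(C)(C)C)cc1)C2(C)C.[O-]S(=O)(=O)C(F)(F)F | intermediate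
13 | 3,5-bis(methoxymethoxy)phenylmagnesium bromide | COCOc1cc([Mg]Br)cc(OCOC)c1 | intermediate
14 | bromomagnesium [3,5-bis(methoxymethoxy)phenyl]{2,6-bis(tert-butoxycarbonyloxy)-4-[6-(tert-butoxycarbonyloxy)-1-benzofuran-2-yl]phenyl}methanolate (racemic, centre erased in the next events) | COCOc1cc(cc(OCOC)c1)C(O[Mg]Br)c1c(OC(=O)OC(C)(C)C)cc(cc1OC(=O)OC(C)(C)C)-c1cc2ccc(OC(=O)OC(C)(C)C)cc2o1 | intermediate
15 | bromomagnesium 2-{[3,5-bis(methoxymethoxy)phenyl](tert-butoxycarbonyloxy)methyl}-3-(tert-butoxycarbonyloxy)-5-[6-(tert-butoxycarbonyloxy)-1-benzofuran-2-yl]phenolate (racemic) | COCOc1cc(cc(OCOC)c1)C(OC(=O)OC(C)(C)C)c1c(O[Mg]Br)cc(cc1OC(=O)OC(C)(C)C)-c1cc2ccc(OC(=O)OC(C)(C)C)cc2o1 | intermediate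
16 | 6-[3,5-bis(methoxymethoxy)benzylidene]-5-(tert-butoxycarbonyloxy)-3-[6-(tert-butoxycarbonyloxy)-1-benzofuran-2-yl]cyclohexa-2,4-dien-1-one (ortho-quinone methide, alkene geometry not fixed) | COCOc1cc(C=C2C(=O)C=C(C=C2OC(=O)OC(C)(C)C)c2cc3ccc(OC(=O)OC(C)(C)C)cc3o2)cc(OCOC)c1 | intermediate
17 | (1R,4R,5R,6R)-4,7,7-trimethyl-6-thiabicyclo[3.2.1]octan-6-ium-6-yl [4-(tert-butoxycarbonyloxy)phenyl]methanide (sulfonium benzylide) | C[C@@H]1CC[C@@H]2C[C@H]1[S@@+]([CH-]c1ccc(OC(=O)OC(C)(C)C)cc1)C2(C)C | intermediate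
18 | 2-{(1S,2R)-1-[3,5-bis(methoxymethoxy)phenyl]-2-[4-(tert-butoxycarbonyloxy)phenyl]-2-[(1R,4R,5R)-4,7,7-trimethyl-6-thiabicyclo[3.2.1]octan-6-ium-6-yl]ethyl}-3-(tert-butoxycarbonyloxy)-5-[6-(tert-butoxycarbonyloxy)-1-benzofuran-2-yl]phenolate (betaine) | CC(C)(C)OC(=O)Oc1ccc(cc1)[C@H]([S@@+]2[C@@H]3C[C@@H](CC[C@H]3C)C2(C)C)[C@H](c2c([O-])cc(cc2OC(=O)OC(C)(C)C)-c2cc3ccc(OC(=O)OC(C)(C)C)cc3o2)c2cc(OCOC)cc(OCOC)c2 | intermediate
19 | tert-butyl 4-[(2S,3S)-3-[3,5-bis(methoxymethoxy)phenyl]-4-(tert-butoxycarbonyloxy)-6-[6-(tert-butoxycarbonyloxy)-1-benzofuran-2-yl]-2,3-dihydro-1-benzofuran-2-yl]phenyl carbonate | CC(C)(C)OC(=O)Oc1ccc([C@H]2Oc3cc(-c4cc5ccc(OC(=O)OC(C)(C)C)cc5o4)cc(OC(=O)OC(C)(C)C)c3[C@@H]2c2cc(OCOC)cc(OCOC)c2)cc1 | intermediate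
20 | (2S,3S)-3-(3,5-dihydroxyphenyl)-6-(6-hydroxy-1-benzofuran-2-yl)-2-(4-hydroxyphenyl)-2,3-dihydro-1-benzofuran-4-ol | Oc1ccc([C@H]2Oc3cc(-c4cc5ccc(O)cc5o4)cc(O)c3[C@@H]2c2cc(O)cc(O)c2)cc1 | target

Total step count: 9
Longest linear sequence: 5 steps (1 → 3 → 4 → 5 → 19 → 20, or 8 → 9 → 10 → 12 → 19 → 20)

**Steps most likely to fail**

**Step 8.** The ylide may be lost to proton or acyl transfer from the carbonates before the quinone methide is released. The quinone methide may dimerise. The addition may show poor simple diastereoselectivity, or the closure may ionise and erode the enantiomeric purity.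

The fallback uses known reaction types only, keeps salt 12 as the source of chirality and still closes ring C at O1–C2. It sets out from 4 (together with 12 and 7) and returns at 20.
- Triol 4 is protected with MOMCl/iPr2NEt to give 2,6-bis(methoxymethoxy)-4-[6-(methoxymethoxy)-1-benzofuran-2-yl]benzaldehyde F1.
- Benzylide 17, made from 12 with LiN(SiMe3)2 at −78 °C, is combined with F1 in an asymmetric sulfur-ylide epoxidation (Corey–Chaykovsky type). This should give tert-butyl 4-[(2R,3R)-3-{2,6-bis(methoxymethoxy)-4-[6-(methoxymethoxy)-1-benzofuran-2-yl]phenyl}oxiran-2-yl]phenyl carbonate F2.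
- Grignard reagent 13 with CuI (cat.) in THF at −40 °C opens the epoxide with inversion at the carbon next to the electron-rich 2,6-dioxygenated ring. The product should be tert-butyl 4-[(1S,2S)-2-[3,5-bis(methoxymethoxy)phenyl]-2-{2,6-bis(methoxymethoxy)-4-[6-(methoxymethoxy)-1-benzofuran-2-yl]phenyl}-1-hydroxyethyl]phenyl carbonate F3.
- HCl in MeOH then removes all protecting groups and ionises the benzylic alcohol to the protonated para-quinone methide. A flanking phenol closes 5-exo-trig onto C2, trans to the fixed (S)-C3, to give 20.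

**Step 9.** Acid may open the C2–O1 bond faster than the acetals fall, which would lead to oligomerisation, and tert-butyl cations may alkylate the resorcinol rings.

The fallback removes acid from the endgame by changing the protecting-group plan. It sets out from 6 and returns at 20.
- TBSCl/imidazole converts 6 into 1-bromo-3,5-bis(tert-butyldimethylsilyloxy)benzene F4.
- The Grignard reagent of F4 replaces 13 in step 8 and should give tert-butyl 4-[(2S,3S)-3-[3,5-bis(tert-butyldimethylsilyloxy)phenyl]-4-(tert-butoxycarbonyloxy)-6-[6-(tert-butoxycarbonyloxy)-1-benzofuran-2-yl]-2,3-dihydro-1-benzofuran-2-yl]phenyl carbonate F5.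
- K2CO3 in MeOH/THF at 0 → 25 °C cleaves the aryl carbonates and the aryl silyl ethers by methanolysis, and mild acidification then gives 20.

**Step 2.** The benzofuran methyl ether may resist cleavage, or the electron-rich 2-arylbenzofuran aldehyde may degrade under prolonged exposure to BBr3.

The fallback never installs that ether and builds rings E/F from free phenols. It sets out from 1 and returns at 4.
- BCl3 in CH2Cl2 cleaves only the two chelated ortho ethers of 1 to give 4-bromo-2,6-dihydroxybenzaldehyde F6.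
- Sonogashira coupling with ethynyltrimethylsilane (PdCl2(PPh3)2, CuI, Et3N) gives 2,6-dihydroxy-4-[(trimethylsilyl)ethynyl]benzaldehyde F7.
- K2CO3/MeOH gives 4-ethynyl-2,6-dihydroxybenzaldehyde F8.
- A second Sonogashira coupling with commercial 4-iodobenzene-1,3-diol, followed in the same flask by 5-endo-dig cyclisation of the ortho hydroxyl group onto the alkyne, gives 4.

**Further compounds**
F1 | step 8 | 2,6-bis(methoxymethoxy)-4-[6-(methoxymethoxy)-1-benzofuran-2-yl]benzaldehyde | COCOc1ccc2cc(-c3cc(OCOC)c(C=O)c(OCOC)c3)oc2c1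
F2 | step 8 | tert-butyl 4-[(2R,3R)-3-{2,6-bis(methoxymethoxy)-4-[6-(methoxymethoxy)-1-benzofuran-2-yl]phenyl}oxiran-2-yl]phenyl carbonate | CC(C)(C)OC(=O)Oc1ccc(cc1)[C@H]1O[C@@H]1c1c(OCOC)cc(cc1OCOC)-c1cc2ccc(OCOC)cc2o1
F3 | step 8 | tert-butyl 4-[(1S,2S)-2-[3,5-bis(methoxymethoxy)phenyl]-2-{2,6-bis(methoxymethoxy)-4-[6-(methoxymethoxy)-1-benzofuran-2-yl]phenyl}-1-hydroxyethyl]phenyl carbonate | CC(C)(C)OC(=O)Oc1ccc(cc1)[C@@H](O)[C@H](c1c(OCOC)cc(cc1OCOC)-c1cc2ccc(OCOC)cc2o1)c1cc(OCOC)cc(OCOC)c1
F4 | step 9 | 1-bromo-3,5-bis(tert-butyldimethylsilyloxy)benzene | CC(C)(C)[Si](C)(C)Oc1cc(Br)cc(O[Si](C)(C)C(C)(C)C)c1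
F5 | step 9 | tert-butyl 4-[(2S,3S)-3-[3,5-bis(tert-butyldimethylsilyloxy)phenyl]-4-(tert-butoxycarbonyloxy)-6-[6-(tert-butoxycarbonyloxy)-1-benzofuran-2-yl]-2,3-dihydro-1-benzofuran-2-yl]phenyl carbonate | CC(C)(C)OC(=O)Oc1ccc([C@H]2Oc3cc(-c4cc5ccc(OC(=O)OC(C)(C)C)cc5o4)cc(OC(=O)OC(C)(C)C)c3[C@@H]2c2cc(O[Si](C)(C)C(C)(C)C)cc(O[Si](C)(C)C(C)(C)C)c2)cc1
F6 | step 2 | 4-bromo-2,6-dihydroxybenzaldehyde | O=Cc1c(O)cc(Br)cc1O
F7 | step 2 | 2,6-dihydroxy-4-[(trimethylsilyl)ethynyl]benzaldehyde | C[Si](C)(C)C#Cc1cc(O)c(C=O)c(O)c1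
F8 | step 2 | 4-ethynyl-2,6-dihydroxybenzaldehyde | C#Cc1cc(O)c(C=O)c(O)c1
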